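The runs were computed from invented constants.

**The constants.** I can read two constants from these runs. Both are slopes of ln(charge over what is left) for the left-handed substrate, a pseudo-first-order view that takes the falling substrate out of the curve.

in all of them: left-handed substrate 0.011 M; right-handed substrate 0.011 M; partner 0.0121 M
- north: precatalyst 0.37 mM; the very flask that is asked about, followed so far
- west: precatalyst 0.25 mM; run made earlier
- flask: precatalyst 0.37 mM; time 1.0 h

- north (time / min: left-handed substrate / %, right-handed substrate / %, left-handed product / %): 5.00: 39, 52, 13; 10.0: 29, 49, 23; 15.0: 20, 49, 33; 20.0: 18, 50, 33
- west (time / min: left-handed substrate / %, right-handed substrate / %, left-handed product / %): 3.00: 46, 50, 5; 8.00: 36, 47, 15; 15.0: 29, 48, 22; 25.0: 19, 48, 27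

(readings scatter by 1.5 percentage points)

- free catalyst is single-handed; left-handed substrate and right-handed substrate are mirror images of each other, charged as a racemate, each of them at the stated concentration
- an excess is below zero if the other one leads

1. part of the left-handed substrate and right-handed substrate charged together that has reacted at 1.0 h
2. excess of left-handed product over right-handed product in the product at 1.0 h
3. excess of right-handed substrate over left-handed substrate among what is left of the two at 1.0 h

**The curve.** In north the slope from 5.00 min to 15.0 min is 0.0668 /min. Then comes a knee, and up to 20.0 min the slope is 0.0211 /min, about a third of the first. So the readings bend towards a level. West and north differ in their precatalyst charge, their other charges being equal, so I compare the two by that charge.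

**The reach.** The last west reading gives 3.87 /mM for the reach per catalyst, the logarithm above divided by the precatalyst charged. North has so far reached 2.76 /mM, less than west, so north still has some way to fall. Held for this flask, the reach puts c(left-handed substrate) at a level of 11.9% of the two substrates charged. That is the reading to watch after the knee. West's last reading shows 2 percentage points of right-handed substrate gone. With that loss I commit to c 40.1%, eP 90.0% and eS 60.3%.

**The forecast.** It gives c 52% (45% to 55%), eP 83% and eS 90%, carrying a roughly first-order decay on to the hour, though “the last points hint at some catalyst decay”. My c lies below its range.

    partner + free catalyst + right-handed substrate → free catalyst + right-handed product (k = 28.7 /M²/s)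
    partner + free catalyst → spent catalyst A (k = 0.0528 /M/s)
    precatalyst → free catalyst (k = 0.00260 /s)
    partner + free catalyst + left-handed substrate → free catalyst + left-handed product (k = 876 /M²/s)
    free catalyst → spent catalyst B (k = 8.84 × 10⁻⁴ /s)

**The stop.** The flask gives c 41.0%, eP 88.4% and eS 61.5%, and its reach is 4.00 /mM. At 0.131 h free catalyst has a half-life of 0.22 h by its step to spent catalyst B, shorter than the time. At 1.00 h, with 3.35% of free catalyst left, the half-life of left-handed substrate by its step to left-handed product is 5.9 h, longer than the time. For a neighbouring flask charged with 1.5 × 10⁻⁴ M of precatalyst, my reach predicts 28.0% left-handed substrate. That flask holds 22.6%, a reach of 5.30 /mM, with 47% of its partner left.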